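**Retrosynthetic overview**
1. Target ⇐ 4-hydroxy enone: the C–Br bond is made last, by α'-bromination anti to the existing hydroxyl (trans-bromohydrin under substrate control).
2. 4-Hydroxy enone ⇐ acyclic 10-hydroxy-9,12-diketone: intramolecular aldol condensation closes the only ring made in the route.
3. Hydroxy diketone ⇐ (S)-epoxy ketone + (4Z)-hept-4-enal: light-driven decatungstate/nickel addition of the formyl C–H across the terminal epoxide C–O bond (the later ring bond between C=O and CHBr); the carbinol centre is untouched.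
4. Epoxy ketone ⇐ potassium (S)-glycidate + methyl 8-bromooctanoate (Negishi acylation). Ring order: the oxirane is bought and opened in step 2; the cyclopentenone is closed in step 3.

Assumption: potassium (2S)-oxirane-2-carboxylate is bought enantiopure (the commercial salt of (S)-glycidic acid) and is the only source of chirality.

**Step 1**
Reactants: 1 potassium (2S)-oxirane-2-carboxylate; 2 methyl 8-bromooctanoate
Product: 5 methyl 9-oxo-9-[(2S)-oxiran-2-yl]nonanoate, via acid chloride 3 (not isolated), via alkylzinc bromide 4 (not isolated)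
Conditions: (COCl)2, DMF (cat.), CH2Cl2, 0 °C; then 4 (from 2, Zn, LiCl, THF, 50 °C), Pd(PPh3)4 (3 mol%), THF, 0 to 20 °C
Reagents that add atoms: none
Why: Negishi acylation: the salt gives the acid chloride without free HCl or α-deprotonation, and the ester-tolerant alkylzinc couples at the acyl carbon faster than zinc halides open the electron-poor epoxide, so the bought (S) centre is carried through unchanged.

**Step 2**
Reactants: 5 methyl 9-oxo-9-[(2S)-oxiran-2-yl]nonanoate; 6 (4Z)-hept-4-enal (1.5 equiv)
Product: 8 methyl (10S,15Z)-10-hydroxy-9,12-dioxooctadec-15-enoate, via bromohydrin 7 (not isolated)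
Conditions: (Bu4N)4[W10O32] (2 mol%), NiBr2(MeOCH2CH2OMe) (5 mol%), 4,4'-di-tert-butyl-2,2'-bipyridine (6 mol%), pyridinium bromide (20 mol%), MeCN, 390 nm LEDs, 25 °C
Reagents that add atoms: none
Why: Proposed new method: a formal hydroacylation of an epoxide. Photoexcited decatungstate abstracts the formyl hydrogen of 6 to give an acyl radical, and the reduced decatungstate passes its electron to nickel and releases a proton. Proton and bromide open the terminal epoxide of 5 reversibly at the unhindered CH2 to bromohydrin 7, whose primary C–Br bond adds to low-valent nickel. Capture of the acyl radical and C(sp2)–C(sp3) reductive elimination give the β-hydroxy ketone and return HBr, so the reaction is redox-neutral with no stoichiometric by-product. The C10 carbinol carbon is never a reacting centre and keeps the bought configuration ((S) by CIP in 8). The closest known reaction types are the decatungstate- or quinuclidine-mediated nickel-catalysed C–H arylation and alkylation of aldehydes with organic bromides, and nickel-catalysed epoxide cross-couplings through in situ halohydrins.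

**Step 3**
Reactants: 8 methyl (10S,15Z)-10-hydroxy-9,12-dioxooctadec-15-enoate
Product: 10 methyl 8-[(5S)-5-hydroxy-3-oxo-2-[(2Z)-pent-2-en-1-yl]cyclopent-1-en-1-yl]octanoate, via aldol adduct 9 (not isolated)
Conditions: Na2CO3/NaHCO3 buffer (pH 10), MeOH/H2O, 20 °C
Reagents that add atoms: none
Why: Intramolecular aldol condensation (the classical ring closure of 3-hydroxy-2,5-diketones to rethrolones): the C13 enolate of the unhindered C12 ketone attacks the more electrophilic α-hydroxy ketone C9 and E1cB loss of water gives the tetrasubstituted enone; the carbinol centre is not a reacting centre, and the mild buffer is chosen to keep it from epimerising and to spare the methyl ester.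

**Step 4**
Reactants: 10 methyl 8-[(5S)-5-hydroxy-3-oxo-2-[(2Z)-pent-2-en-1-yl]cyclopent-1-en-1-yl]octanoate
Product: 13 methyl 8-[(4S,5R)-4-bromo-5-hydroxy-3-oxo-2-[(2Z)-pent-2-en-1-yl]cyclopent-1-en-1-yl]octanoate, via bis-silyl dienol ether 11 (not isolated), via silyl-protected bromoketone 12 (not isolated)
Conditions: LiN(SiMe3)2 (2.1 equiv), Me3SiCl (2.3 equiv), THF, −78 °C; then N-bromosuccinimide (1.05 equiv), −78 °C; then aqueous citric acid, 0 °C
Reagents that add atoms: N-bromosuccinimide, O=C1CCC(=O)N1Br
Why: Silyl enol ether α-halogenation: kinetic deprotonation at the only α' carbon (ring C4) with in situ silylation gives the 2-silyloxydiene, which is brominated at that carbon from the face opposite the neighbouring silyloxy group, so Br ends trans to the oxygen ((4S,5R), also the more stable isomer); cold acid then removes the silyl ether without closing the bromohydrin to an epoxide.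

**Compound list**
1 | potassium (2S)-oxirane-2-carboxylate | [K+].[O-]C(=O)[C@@H]1CO1 | starting material
2 | methyl 8-bromooctanoate | COC(=O)CCCCCCCBr | starting material
3 | (2S)-oxirane-2-carbonyl chloride | ClC(=O)[C@@H]1CO1 | intermediate
4 | (8-methoxy-8-oxooctyl)zinc bromide | COC(=O)CCCCCCC[Zn]Br | intermediate
5 | methyl 9-oxo-9-[(2S)-oxiran-2-yl]nonanoate | COC(=O)CCCCCCCC(=O)[C@@H]1CO1 | intermediate
6 | (4Z)-hept-4-enal | CC/C=C\CCC=O | starting material
7 | methyl (10R)-11-bromo-10-hydroxy-9-oxoundecanoate | COC(=O)CCCCCCCC(=O)[C@@H](O)CBr | intermediate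
8 | methyl (10S,15Z)-10-hydroxy-9,12-dioxooctadec-15-enoate | COC(=O)CCCCCCCC(=O)[C@@H](O)CC(=O)CC/C=C\CC | intermediate
9 | methyl 8-[(5S)-1,5-dihydroxy-3-oxo-2-[(2Z)-pent-2-en-1-yl]cyclopentyl]octanoate (mixture at ring C1 and C2) | CC/C=C\CC1C(O)(CCCCCCCC(=O)OC)[C@@H](O)CC1=O | intermediate
10 | methyl 8-[(5S)-5-hydroxy-3-oxo-2-[(2Z)-pent-2-en-1-yl]cyclopent-1-en-1-yl]octanoate | CC/C=C\CC1=C(CCCCCCCC(=O)OC)[C@@H](O)CC1=O | intermediate
11 | methyl 8-[(5S)-2-[(2Z)-pent-2-en-1-yl]-3,5-bis[(trimethylsilyl)oxy]cyclopenta-1,3-dien-1-yl]octanoate | CC/C=C\CC1=C(CCCCCCCC(=O)OC)[C@@H](O[Si](C)(C)C)C=C1O[Si](C)(C)C | intermediate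
12 | methyl 8-[(4S,5R)-4-bromo-3-oxo-2-[(2Z)-pent-2-en-1-yl]-5-[(trimethylsilyl)oxy]cyclopent-1-en-1-yl]octanoate | CC/C=C\CC1=C(CCCCCCCC(=O)OC)[C@@H](O[Si](C)(C)C)[C@H](Br)C1=O | intermediate
13 | methyl 8-[(4S,5R)-4-bromo-5-hydroxy-3-oxo-2-[(2Z)-pent-2-en-1-yl]cyclopent-1-en-1-yl]octanoate | CC/C=C\CC1=C(CCCCCCCC(=O)OC)[C@@H](O)[C@H](Br)C1=O | target

**Step count and risks**
Total step count: 4. Longest linear sequence: 4 steps (1 → 5 → 8 → 10 → 13).

The three steps most likely to fail are steps 2, 3 and 4.

Step 2 is the new reaction. It can fail through bromide attack at the carbonyl-flanked epoxide carbon, through nickel- or acid-induced rearrangement of the epoxy ketone, through loss of HBr from 7, or through bromine-atom-mediated drift of the Z alkene towards E. The fallback uses only known chemistry and keeps the light-driven nickel C–C coupling in its established form. It sets out from 5: LiBr/AcOH in THF gives 7 as an isolated compound, and Et3SiCl/imidazole converts it into methyl (10R)-11-bromo-9-oxo-10-[(triethylsilyl)oxy]undecanoate F1. F1 and 6 are joined by the established aldehyde C–H alkylation with alkyl bromides (NiBr2(dtbbpy), quinuclidine, Ir[dF(CF3)ppy]2(dtbbpy)PF6, K2CO3, dioxane, 450 nm) to give methyl (10S,15Z)-9,12-dioxo-10-[(triethylsilyl)oxy]octadec-15-enoate F2. AcOH/THF/H2O removes the silyl group and the route is rejoined at 8.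

Step 3 can erode the C10 configuration (enolisation towards C10, or retro-aldol and re-aldol, before the ring closes). It can also give the isomeric enone from the other aldol mode (C8 enolate onto the C12 ketone). The fallback changes the ring closure to an intramolecular Horner–Wadsworth–Emmons olefination and sets out from 5:
- t-BuMe2SiCl/NaI in MeCN opens the epoxide to methyl (10R)-10-[(tert-butyldimethylsilyl)oxy]-11-iodo-9-oxoundecanoate F3.
- (Diethoxyphosphoryl)acetic acid is alkylated as its dianion (LiN(iPr)2, 2 equiv) with (2Z)-1-bromopent-2-ene to (4Z)-2-(diethoxyphosphoryl)hept-4-enoic acid F4.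
- Nickel-catalysed reductive acyl–alkyl coupling of F4 (activated in situ with Boc2O) with F3 (Ni(acac)2, 4,4'-di-tert-butyl-2,2'-bipyridine, Zn, MgCl2, DMA) gives methyl (10S,15Z)-10-[(tert-butyldimethylsilyl)oxy]-13-(diethoxyphosphoryl)-9,12-dioxooctadec-15-enoate F5.
- K2CO3/18-crown-6 in toluene deprotonates only the doubly activated C13–H, which fixes the regiochemistry and leaves C10 alone, and closes the ring to methyl 8-[(5S)-5-[(tert-butyldimethylsilyl)oxy]-3-oxo-2-[(2Z)-pent-2-en-1-yl]cyclopent-1-en-1-yl]octanoate F6.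
- HF·pyridine rejoins the route at 10.

Step 4 can fail through γ-deprotonation or a [1,5]-hydrogen shift in 11 (which would erode the carbinol centre), through enolisation of the methyl ester, through closure of the trans-bromohydrin to the epoxide if the mixture warms before the acid quench, or through cis/trans mixtures. The fallback switches from the kinetic silyl dienol ether to a thermodynamic enol bromination on an O-acyl derivative and sets out from 10. Ac2O/pyridine gives methyl 8-[(5S)-5-(acetyloxy)-3-oxo-2-[(2Z)-pent-2-en-1-yl]cyclopent-1-en-1-yl]octanoate F7. Pyrrolidone hydrotribromide in THF brominates the ketone enol in preference to the isolated alkene, and the HBr formed equilibrates the α-bromo ketone to the trans isomer, methyl 8-[(4S,5R)-5-(acetyloxy)-4-bromo-3-oxo-2-[(2Z)-pent-2-en-1-yl]cyclopent-1-en-1-yl]octanoate F8. HCl in MeOH (from AcCl) cleaves the acetate and rejoins the route at 13.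

**Further compounds**
F1 | step 2 | methyl (10R)-11-bromo-9-oxo-10-[(triethylsilyl)oxy]undecanoate | COC(=O)CCCCCCCC(=O)[C@@H](O[Si](CC)(CC)CC)CBr
F2 | step 2 | methyl (10S,15Z)-9,12-dioxo-10-[(triethylsilyl)oxy]octadec-15-enoate | COC(=O)CCCCCCCC(=O)[C@@H](O[Si](CC)(CC)CC)CC(=O)CC/C=C\CC
F3 | step 3 | methyl (10R)-10-[(tert-butyldimethylsilyl)oxy]-11-iodo-9-oxoundecanoate | COC(=O)CCCCCCCC(=O)[C@@H](O[Si](C)(C)C(C)(C)C)CI
F4 | step 3 | (4Z)-2-(diethoxyphosphoryl)hept-4-enoic acid | CC/C=C\CC(C(=O)O)P(=O)(OCC)OCC
F5 | step 3 | methyl (10S,15Z)-10-[(tert-butyldimethylsilyl)oxy]-13-(diethoxyphosphoryl)-9,12-dioxooctadec-15-enoate | COC(=O)CCCCCCCC(=O)[C@@H](O[Si](C)(C)C(C)(C)C)CC(=O)C(C/C=C\CC)P(=O)(OCC)OCC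
F6 | step 3 | methyl 8-[(5S)-5-[(tert-butyldimethylsilyl)oxy]-3-oxo-2-[(2Z)-pent-2-en-1-yl]cyclopent-1-en-1-yl]octanoate | CC/C=C\CC1=C(CCCCCCCC(=O)OC)[C@@H](O[Si](C)(C)C(C)(C)C)CC1=O
F7 | step 4 | methyl 8-[(5S)-5-(acetyloxy)-3-oxo-2-[(2Z)-pent-2-en-1-yl]cyclopent-1-en-1-yl]octanoate | CC/C=C\CC1=C(CCCCCCCC(=O)OC)[C@@H](OC(C)=O)CC1=O
F8 | step 4 | methyl 8-[(4S,5R)-5-(acetyloxy)-4-bromo-3-oxo-2-[(2Z)-pent-2-en-1-yl]cyclopent-1-en-1-yl]octanoate | CC/C=C\CC1=C(CCCCCCCC(=O)OC)[C@@H](OC(C)=O)[C@H](Br)C1=O
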